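## Retrosynthetic overview

1. Both nitrogen rings are opened in one cut. The enamine N1–C7a=C7 is the condensation product of the C2 amine with a C7a ketone, and the azepine bond Cα–Cβ is a hydroformylation bond (Cα from CO, Cβ the terminal carbon of an allyl group on C7). Target 31 ⇒ monocarbocyclic allyl keto carbamate 26.
2. Enabling feature: C7a is shared by the pyrroline and azepine rings, lies 1,4 to N1 (N1–C2–C3–C3a–C7a) and is α to C7, which carries Cδ–Cγ–Cβ. One amine, one ketone and one aldehyde therefore close the five- and seven-membered rings, and the tetrasubstituted C7a=C7 enamine survives the reduction that saturates N1–Cα=Cβ.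
3. 26 ⇒ γ-silyloxy enone 24 (Et2Zn 1,4-addition anti to O–C5, then C7 allylation) ⇒ fused α-methylene lactone 21 (convex-face hydrogenation sets the methyl centre) ⇒ acrylamide 19 (β-epoxidation, amide-assisted 5-exo opening at C3a).
4. 19 ⇒ alkenyl iodide 17 + amino-lactone iodide 7 (Negishi coupling at C3a). 17 comes from enone ketal 8 (transfer hydrogenation sets C5, CBS reduction, Eschenmoser–Claisen from O–C7a to C4, α-methylenation); 7 comes from (R)-Garner's aldehyde 1 and bromomethylacrylate 2.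
5. Ring order: pendant butyrolactone (step 1), carbocycle (bought in 8), fused γ-lactone (step 13), pyrroline and azepine together (step 17).

Key step: step 17

Remark (numbering used below): the core is numbered as a perhydroindole (N1, C2, C3, C3a, C4, C5, C6, C7, C7a); Cα–Cδ are the azepine methylenes from N1 to C7; the α face of the carbocycle is the face of the C3a–O bond, the β face the other.

## Route

Step 1
Reactants: 1 tert-butyl (4R)-4-formyl-2,2-dimethyl-1,3-oxazolidine-3-carboxylate ((R)-Garner's aldehyde); 2 ethyl 2-(bromomethyl)prop-2-enoate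
Product: 4 tert-butyl (4R)-2,2-dimethyl-4-[(2S)-4-methylidene-5-oxooxolan-2-yl]-1,3-oxazolidine-3-carboxylate, via anti hydroxy ester 3 (not isolated)
Conditions: Zn dust, THF/sat. aq. NH4Cl, 0 °C to rt; then PPTS (cat.), toluene, 60 °C
Reagents that add atoms: none
Why: Zinc-mediated Barbier 2-(alkoxycarbonyl)allylation (Dreiding–Schmidt) of the non-chelating N,O-acetonide aldehyde should follow the Felkin–Anh mode and set the carbinol centre anti (S) to the C–N centre, and mild acid then closes the γ-lactone with loss of ethanol.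

Step 2
Reactants: 4 α-methylene lactone
Product: 5 tert-butyl (4R)-2,2-dimethyl-4-[(2S,4S)-4-methyl-5-oxooxolan-2-yl]-1,3-oxazolidine-3-carboxylate
Conditions: H2 (1 atm), 5% Rh/Al2O3, EtOAc, rt
Reagents that add atoms: none
Why: Catalytic hydrogenation of an α-methylene-γ-butyrolactone delivers hydrogen to the face opposite the bulky γ-oxazolidinyl group, so the methyl should end cis to it (4S).

Step 3
Reactants: 5 cis-methyl lactone acetonide
Product: 6 tert-butyl N-{(1R)-2-hydroxy-1-[(2S,4S)-4-methyl-5-oxooxolan-2-yl]ethyl}carbamate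
Conditions: p-TsOH·H2O (10 mol%), MeOH, 0 °C to rt
Reagents that add atoms: none
Why: Acid-catalysed transketalization removes the N,O-isopropylidene group while the Boc group and the γ-lactone persist.

Step 4
Reactants: 6 N-Boc amino alcohol
Product: 7 tert-butyl N-{(1S)-2-iodo-1-[(2S,4S)-4-methyl-5-oxooxolan-2-yl]ethyl}carbamate
Conditions: I2, PPh3, imidazole, CH2Cl2, 0 °C to rt
Reagents that add atoms: iodine (II)
Why: Appel-type (Garegg–Samuelsson) iodination of the primary alcohol touches no stereocentre (the descriptor changes only through CIP priority).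

Step 5
Reactants: 8 1,4-dioxaspiro[4.5]dec-6-en-8-one
Product: 9 (8R)-1,4-dioxaspiro[4.5]dec-6-en-8-ol
Conditions: RuCl(p-cymene)[(R,R)-TsDPEN] (1 mol%), HCO2H/Et3N (5:2), CH2Cl2, rt
Reagents that add atoms: none
Why: Noyori asymmetric transfer hydrogenation reduces the enone carbonyl 1,2-selectively, and the (R,R) ligand should give the 8R carbinol (future C5) by the aryl/alkenyl ketone model.

Step 6
Reactants: 9 (R)-allylic alcohol
Product: 10 tert-butyl{[(8R)-1,4-dioxaspiro[4.5]dec-6-en-8-yl]oxy}dimethylsilane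
Conditions: TBSCl, imidazole, DMF, rt
Reagents that add atoms: tert-butyldimethylsilyl chloride (CC(C)(C)[Si](C)(C)Cl)
Why: Standard silylation of a secondary allylic alcohol.

Step 7
Reactants: 10 silyl ether ketal
Product: 11 (4R)-4-[(tert-butyldimethylsilyl)oxy]cyclohex-2-en-1-one
Conditions: montmorillonite K10, wet CH2Cl2, rt
Reagents that add atoms: water (O)
Why: Mild clay-catalysed ketal hydrolysis unveils the enone (C7a=O, C3a=C4) without cleaving the secondary silyl ether or eliminating the γ-oxygen.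

Step 8
Reactants: 11 γ-silyloxy enone
Product: 12 (4R)-4-[(tert-butyldimethylsilyl)oxy]-2-iodocyclohex-2-en-1-one
Conditions: I2, pyridine, CH2Cl2, 0 °C to rt
Reagents that add atoms: iodine (II)
Why: Johnson α-iodination of an enone proceeds by pyridine conjugate addition, iodination of the enolate and elimination, placing iodine on C3a.

Step 9
Reactants: 12 α-iodo enone
Product: 13 (1S,4R)-4-[(tert-butyldimethylsilyl)oxy]-2-iodocyclohex-2-en-1-ol (cis)
Conditions: (R)-2-methyl-CBS-oxazaborolidine (20 mol%), BH3·SMe2, THF, −30 °C; MeOH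
Reagents that add atoms: none
Why: Corey–Bakshi–Shibata reduction, for which α-halo enones are privileged substrates, should set the C7a carbinol as 1S under reagent control, cis to the C5 silyloxy group.

Step 10
Reactants: 13 cis iodo allylic alcohol
Product: 15 2-{(1R,6R)-6-[(tert-butyldimethylsilyl)oxy]-2-iodocyclohex-2-en-1-yl}-N,N-dimethylacetamide, via ketene N,O-acetal 14 (not isolated)
Conditions: MeC(OMe)2NMe2 (5 equiv), xylene, 140 °C
Reagents that add atoms: N,N-dimethylacetamide dimethyl acetal (CC(OC)(OC)N(C)C)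
Why: Eschenmoser–Claisen rearrangement: the suprafacial [3,3] shift transfers the C7a–O chirality to C4, so the new C–C bond lies on the α face cis to O–C5, and no α-stereocentre is created.

Step 11
Reactants: 15 iodo alkenyl acetamide
Product: 17 2-{(1R,6R)-6-[(tert-butyldimethylsilyl)oxy]-2-iodocyclohex-2-en-1-yl}-N,N-dimethylprop-2-enamide, via Mannich base 16 (not isolated)
Conditions: LDA, THF, −78 °C; CH2=NMe2+ I−, −78 °C to rt; then MeI, MeOH, rt; then DBU, CH2Cl2, rt
Reagents that add atoms: Eschenmoser's salt (C=[N+](C)C.[I-])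
Why: Amide enolate Mannich reaction followed by quaternization and E1cB elimination gives the α-methylene amide; the ring stereocentres are not enolizable and the strong base is used before the base-sensitive lactone fragment is attached.

Step 12
Reactants: 7 amino-lactone iodide; 17 iodo alkenyl acrylamide
Product: 19 2-[(1R,6R)-2-{(2R)-2-[(tert-butoxycarbonyl)amino]-2-[(2S,4S)-4-methyl-5-oxooxolan-2-yl]ethyl}-6-[(tert-butyldimethylsilyl)oxy]cyclohex-2-en-1-yl]-N,N-dimethylprop-2-enamide, via alkylzinc iodide 18 (not isolated)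
Conditions: 7, Zn dust (I2-activated), DMF, rt; then 17, Pd2(dba)3 (2.5 mol%), SPhos (5 mol%), 50 °C
Reagents that add atoms: none
Why: Negishi cross-coupling of a Jackson-type carbamate-stabilized β-amido alkylzinc iodide with the alkenyl iodide forms the C3–C3a bond; all stereocentres are spectators.

Step 13
Reactants: 19 coupled acrylamide
Product: 21 tert-butyl N-{(1R)-2-[(3aR,4R,7R,7aR)-4-[(tert-butyldimethylsilyl)oxy]-7-hydroxy-3-methylidene-2-oxo-octahydro-1-benzofuran-7a-yl]-1-[(2S,4S)-4-methyl-5-oxooxolan-2-yl]ethyl}carbamate, via β-epoxide 20 (not isolated)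
Conditions: mCPBA, NaHCO3, CH2Cl2, 0 °C; then CSA (20 mol%), CH2Cl2/H2O, rt
Reagents that add atoms: mCPBA (OOC(=O)c1cccc(Cl)c1); water (O)
Why: Peracid epoxidation of the only electron-rich alkene should occur on the β face, anti to the C4 side chain; acid then triggers 5-exo opening at the tertiary carbon C3a by the amide oxygen with inversion (cis-fused lactone, C3a–O α, C7a–OH β), and hydrolysis of the iminium ether releases dimethylamine.

Step 14
Reactants: 21 fused α-methylene lactone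
Product: 22 tert-butyl N-{(1R)-2-[(3R,3aR,4R,7R,7aR)-4-[(tert-butyldimethylsilyl)oxy]-7-hydroxy-3-methyl-2-oxo-octahydro-1-benzofuran-7a-yl]-1-[(2S,4S)-4-methyl-5-oxooxolan-2-yl]ethyl}carbamate
Conditions: H2 (1 atm), 10% Pd/C, EtOAc, rt
Reagents that add atoms: none
Why: Heterogeneous hydrogenation of the exocyclic methylene of a cis-fused lactone delivers hydrogen from the convex face (the side of H-4, away from the carbocycle and the α-silyloxy group at C5), so the methyl should end cis to C5 (3R) as in the target.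

Step 15
Reactants: 22 hydroxy lactone
Product: 24 tert-butyl N-{(1R)-2-[(3R,3aR,4R,7aR)-4-[(tert-butyldimethylsilyl)oxy]-3-methyl-2,7-dioxo-2,3,3a,4,7,7a-hexahydro-1-benzofuran-7a-yl]-1-[(2S,4S)-4-methyl-5-oxooxolan-2-yl]ethyl}carbamate, via C7a ketone 23 (not isolated)
Conditions: IBX (4 equiv), DMSO/fluorobenzene (1:2), 70 °C
Reagents that add atoms: none
Why: IBX oxidizes the secondary alcohol to the C7a ketone and then dehydrogenates it (Nicolaou conditions) toward the only enolizable side, giving the C7=C6 enone that carries the γ-silyloxy group at C5.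

Step 16
Reactants: 24 γ-silyloxy enone
Product: 26 tert-butyl N-{(1R)-2-[(3R,3aR,4R,5S,6S,7aR)-4-[(tert-butyldimethylsilyl)oxy]-5-ethyl-3-methyl-2,7-dioxo-6-(prop-2-en-1-yl)octahydro-1-benzofuran-7a-yl]-1-[(2S,4S)-4-methyl-5-oxooxolan-2-yl]ethyl}carbamate, via zinc enolate 25 (not isolated)
Conditions: Et2Zn (3 equiv), Cu(OTf)2 (5 mol%), P(OEt)3 (10 mol%), toluene, −30 °C; then Pd(PPh3)4 (5 mol%), allyl acetate, 0 °C to rt
Reagents that add atoms: diethylzinc (CC[Zn]CC); allyl acetate (C=CCOC(C)=O)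
Why: Copper-catalysed 1,4-addition of diethylzinc should occur anti to the γ-silyloxy group (ethyl on the β face at C6), and palladium-catalysed allylation of the zinc enolate (Feringa-type tandem) places the allyl group on C7, whose configuration is irrelevant because C7 becomes sp2.

Step 17
Reactants: 26 allyl keto carbamate
Product: 31 target CNP0154902.3, via amino hydroxy ketone 27 (not isolated), via cyclic imine 28 (not isolated), via imino aldehyde 29 (not isolated), via dienamine 30 (not isolated)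
Conditions: TFA/CH2Cl2/H2O (10:10:1), 0 °C to rt, evaporate; then Et3N (1.5 equiv), Rh(acac)(CO)2 (2 mol%), Xantphos (4 mol%), CO/H2 (1:5, 40 bar), toluene/THF, 100 °C
Reagents that add atoms: carbon monoxide ([C-]#[O+])
Why: Aqueous TFA removes Boc and TBS, and after neutralization the C2 amine condenses with the C7a ketone (5-exo-trig addition, then dehydration) to the 1-pyrroline 28, which forms N1–C7a. Rh/Xantphos hydroformylates the C7 allyl group with linear selectivity to aldehyde 29, which forms Cα–Cβ with Cα from CO. The imine–enamine nitrogen then adds to the aldehyde (7-exo-trig), dehydration gives the cross-conjugated dienamine 30, and rhodium hydride hydrogenates only its disubstituted N1–Cα=Cβ enamine; this is a cyclizing hydroaminomethylation (tandem hydroformylation–reductive amination), with intramolecular hydroaminomethylations to azepanes and double reductive aminations of keto aldehydes as closest precedents. No stereocentre is created, the C7 centre is destroyed, and the others are not enolizable under these conditions. The step needs linear regioselectivity (wide-bite-angle Xantphos), N- rather than C7-cyclization (the enamine-aldol at C7 is reversible and cannot dehydrate, whereas the N-adduct is drained by hydrogenation) and chemoselective reduction (ketimines and the tetrasubstituted C7a=C7 enamine are inert to the Rh–H/CO system, which reduces only aldehyde-derived enamines).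

## Compound list

1 | tert-butyl (4R)-4-formyl-2,2-dimethyl-1,3-oxazolidine-3-carboxylate ((R)-Garner's aldehyde) | CC(C)(C)OC(=O)N1[C@@H](C=O)COC1(C)C | starting material
2 | ethyl 2-(bromomethyl)prop-2-enoate | C=C(CBr)C(=O)OCC | starting material
3 | tert-butyl (4R)-4-[(1S)-3-(ethoxycarbonyl)-1-hydroxybut-3-en-1-yl]-2,2-dimethyl-1,3-oxazolidine-3-carboxylate | CC(C)(C)OC(=O)N1[C@@H]([C@@H](O)CC(=C)C(=O)OCC)COC1(C)C | intermediate
4 | tert-butyl (4R)-2,2-dimethyl-4-[(2S)-4-methylidene-5-oxooxolan-2-yl]-1,3-oxazolidine-3-carboxylate | CC(C)(C)OC(=O)N1[C@@H]([C@@H]2CC(=C)C(=O)O2)COC1(C)C | intermediate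
5 | tert-butyl (4R)-2,2-dimethyl-4-[(2S,4S)-4-methyl-5-oxooxolan-2-yl]-1,3-oxazolidine-3-carboxylate | CC(C)(C)OC(=O)N1[C@@H]([C@@H]2C[C@H](C)C(=O)O2)COC1(C)C | intermediate
6 | tert-butyl N-{(1R)-2-hydroxy-1-[(2S,4S)-4-methyl-5-oxooxolan-2-yl]ethyl}carbamate | CC(C)(C)OC(=O)N[C@@H]([C@@H]1C[C@H](C)C(=O)O1)CO | intermediate
7 | tert-butyl N-{(1S)-2-iodo-1-[(2S,4S)-4-methyl-5-oxooxolan-2-yl]ethyl}carbamate | CC(C)(C)OC(=O)N[C@@H]([C@@H]1C[C@H](C)C(=O)O1)CI | intermediate
8 | 1,4-dioxaspiro[4.5]dec-6-en-8-one | O=C1C=CC2(CC1)OCCO2 | starting material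
9 | (8R)-1,4-dioxaspiro[4.5]dec-6-en-8-ol | O[C@H]1C=CC2(CC1)OCCO2 | intermediate
10 | tert-butyl{[(8R)-1,4-dioxaspiro[4.5]dec-6-en-8-yl]oxy}dimethylsilane | CC(C)(C)[Si](C)(C)O[C@H]1C=CC2(CC1)OCCO2 | intermediate
11 | (4R)-4-[(tert-butyldimethylsilyl)oxy]cyclohex-2-en-1-one | CC(C)(C)[Si](C)(C)O[C@H]1C=CC(=O)CC1 | intermediate
12 | (4R)-4-[(tert-butyldimethylsilyl)oxy]-2-iodocyclohex-2-en-1-one | CC(C)(C)[Si](C)(C)O[C@H]1C=C(I)C(=O)CC1 | intermediate
13 | (1S,4R)-4-[(tert-butyldimethylsilyl)oxy]-2-iodocyclohex-2-en-1-ol (cis) | CC(C)(C)[Si](C)(C)O[C@H]1C=C(I)[C@@H](O)CC1 | intermediate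
14 | 1-{[(1S,4R)-4-[(tert-butyldimethylsilyl)oxy]-2-iodocyclohex-2-en-1-yl]oxy}-N,N-dimethylethen-1-amine | CC(C)(C)[Si](C)(C)O[C@H]1C=C(I)[C@@H](OC(=C)N(C)C)CC1 | intermediate
15 | 2-{(1R,6R)-6-[(tert-butyldimethylsilyl)oxy]-2-iodocyclohex-2-en-1-yl}-N,N-dimethylacetamide | CN(C)C(=O)C[C@H]1C(I)=CCC[C@H]1O[Si](C)(C)C(C)(C)C | intermediate
16 | 3-(dimethylamino)-2-{(1R,6R)-6-[(tert-butyldimethylsilyl)oxy]-2-iodocyclohex-2-en-1-yl}-N,N-dimethylpropanamide (both epimers at the new centre) | CN(C)CC(C(=O)N(C)C)[C@H]1C(I)=CCC[C@H]1O[Si](C)(C)C(C)(C)C | intermediate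
17 | 2-{(1R,6R)-6-[(tert-butyldimethylsilyl)oxy]-2-iodocyclohex-2-en-1-yl}-N,N-dimethylprop-2-enamide | C=C(C(=O)N(C)C)[C@H]1C(I)=CCC[C@H]1O[Si](C)(C)C(C)(C)C | intermediate
18 | {(2S)-2-[(tert-butoxycarbonyl)amino]-2-[(2S,4S)-4-methyl-5-oxooxolan-2-yl]ethyl}(iodo)zinc | CC(C)(C)OC(=O)N[C@@H]([C@@H]1C[C@H](C)C(=O)O1)C[Zn]I | intermediate
19 | 2-[(1R,6R)-2-{(2R)-2-[(tert-butoxycarbonyl)amino]-2-[(2S,4S)-4-methyl-5-oxooxolan-2-yl]ethyl}-6-[(tert-butyldimethylsilyl)oxy]cyclohex-2-en-1-yl]-N,N-dimethylprop-2-enamide | C=C(C(=O)N(C)C)[C@H]1C(C[C@@H](NC(=O)OC(C)(C)C)[C@@H]2C[C@H](C)C(=O)O2)=CCC[C@H]1O[Si](C)(C)C(C)(C)C | intermediate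
20 | C3a,C7a β-epoxide of 19 (oxirane anti to the acrylamide side chain and to O–C5) | C=C(C(=O)N(C)C)[C@H]1[C@]2(C[C@@H](NC(=O)OC(C)(C)C)[C@@H]3C[C@H](C)C(=O)O3)O[C@@H]2CC[C@H]1O[Si](C)(C)C(C)(C)C | intermediate
21 | tert-butyl N-{(1R)-2-[(3aR,4R,7R,7aR)-4-[(tert-butyldimethylsilyl)oxy]-7-hydroxy-3-methylidene-2-oxo-octahydro-1-benzofuran-7a-yl]-1-[(2S,4S)-4-methyl-5-oxooxolan-2-yl]ethyl}carbamate | CC(C)(C)OC(=O)N[C@@H]([C@@H]1C[C@H](C)C(=O)O1)C[C@@]12OC(=O)C(=C)[C@@H]1[C@H](O[Si](C)(C)C(C)(C)C)CC[C@H]2O | intermediate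
22 | tert-butyl N-{(1R)-2-[(3R,3aR,4R,7R,7aR)-4-[(tert-butyldimethylsilyl)oxy]-7-hydroxy-3-methyl-2-oxo-octahydro-1-benzofuran-7a-yl]-1-[(2S,4S)-4-methyl-5-oxooxolan-2-yl]ethyl}carbamate | CC(C)(C)OC(=O)N[C@@H]([C@@H]1C[C@H](C)C(=O)O1)C[C@@]12OC(=O)[C@H](C)[C@@H]1[C@H](O[Si](C)(C)C(C)(C)C)CC[C@H]2O | intermediate
23 | tert-butyl N-{(1R)-2-[(3R,3aR,4R,7aR)-4-[(tert-butyldimethylsilyl)oxy]-3-methyl-2,7-dioxo-octahydro-1-benzofuran-7a-yl]-1-[(2S,4S)-4-methyl-5-oxooxolan-2-yl]ethyl}carbamate | CC(C)(C)OC(=O)N[C@@H]([C@@H]1C[C@H](C)C(=O)O1)C[C@@]12OC(=O)[C@H](C)[C@@H]1[C@H](O[Si](C)(C)C(C)(C)C)CCC2=O | intermediate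
24 | tert-butyl N-{(1R)-2-[(3R,3aR,4R,7aR)-4-[(tert-butyldimethylsilyl)oxy]-3-methyl-2,7-dioxo-2,3,3a,4,7,7a-hexahydro-1-benzofuran-7a-yl]-1-[(2S,4S)-4-methyl-5-oxooxolan-2-yl]ethyl}carbamate | CC(C)(C)OC(=O)N[C@@H]([C@@H]1C[C@H](C)C(=O)O1)C[C@@]12OC(=O)[C@H](C)[C@@H]1[C@H](O[Si](C)(C)C(C)(C)C)C=CC2=O | intermediate
25 | ethylzinc enolate of the 6β-ethyl ketone (C7=C7a–O–ZnEt; ring centres as in 26) | CC(C)(C)OC(=O)N[C@@H]([C@@H]1C[C@H](C)C(=O)O1)C[C@@]12OC(=O)[C@H](C)[C@@H]1[C@H](O[Si](C)(C)C(C)(C)C)[C@@H](CC)C=C2O[Zn]CC | intermediate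
26 | tert-butyl N-{(1R)-2-[(3R,3aR,4R,5S,6S,7aR)-4-[(tert-butyldimethylsilyl)oxy]-5-ethyl-3-methyl-2,7-dioxo-6-(prop-2-en-1-yl)octahydro-1-benzofuran-7a-yl]-1-[(2S,4S)-4-methyl-5-oxooxolan-2-yl]ethyl}carbamate | CC(C)(C)OC(=O)N[C@@H]([C@@H]1C[C@H](C)C(=O)O1)C[C@@]12OC(=O)[C@H](C)[C@@H]1[C@H](O[Si](C)(C)C(C)(C)C)[C@@H](CC)[C@H](CC=C)C2=O | intermediate
27 | (3R,3aR,4R,5S,6S,7aR)-7a-{(2R)-2-amino-2-[(2S,4S)-4-methyl-5-oxooxolan-2-yl]ethyl}-5-ethyl-4-hydroxy-3-methyl-6-(prop-2-en-1-yl)hexahydro-1-benzofuran-2,7-dione | N[C@@H]([C@@H]1C[C@H](C)C(=O)O1)C[C@@]12OC(=O)[C@H](C)[C@@H]1[C@H](O)[C@@H](CC)[C@H](CC=C)C2=O | intermediate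
28 | cyclic imine: target core without the azepine, N1=C7a, C7 (either epimer) bearing prop-2-en-1-yl, other centres as in 31 | CC[C@H]1C(CC=C)C2=N[C@@H]([C@@H]3C[C@H](C)C(=O)O3)C[C@]24OC(=O)[C@H](C)[C@@H]4[C@@H]1O | intermediate
29 | imino aldehyde: as 28 with C7 bearing 4-oxobutyl | CC[C@H]1C(CCCC=O)C2=N[C@@H]([C@@H]3C[C@H](C)C(=O)O3)C[C@]24OC(=O)[C@H](C)[C@@H]4[C@@H]1O | intermediate
30 | Cα,Cβ-didehydro target (N1–Cα=Cβ and N1–C7a=C7 enamines; other centres as in 31) | CC[C@H]1C2=C3N(C=CCC2)[C@@H]([C@@H]2C[C@H](C)C(=O)O2)C[C@]32OC(=O)[C@H](C)[C@@H]2[C@@H]1O | intermediate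
31 | CNP0154902.3 (C2 R, C3a R, C4 R, C5 R, C6 S, fused-lactone methyl carbon R, pendant lactone 2S,4S) | CC[C@H]1C2=C3N(CCCC2)[C@@H]([C@@H]2C[C@H](C)C(=O)O2)C[C@]32OC(=O)[C@H](C)[C@@H]2[C@@H]1O | target

## Step count

Total: 17 steps. Longest linear sequence: 13 steps (8 to 31, steps 5–17); the side-chain iodide 7 is made in 4 steps (steps 1–4) and joined in step 12.

## Steps most likely to fail, with fallbacks

Step 17. The cascade may be diverted by reversible enamine-aldol closure at C7 outrunning N-cyclization, by branched hydroformylation, or by over-reduction of the C7a=N unit. The fallback builds the azepine as a lactam. It sets out from 26: TMSOTf/2,6-lutidine then MeOH removes only the Boc group and the amine closes onto C7a to give the silyl-protected cyclic imine F1. Acryloyl chloride/Et3N N-acylates it to the N1-acryloyl enamide F2. Ring-closing metathesis with the second-generation Grubbs catalyst RuCl2(=CHPh)(H2IMes)(PCy3) closes the seven-membered ring to the unsaturated lactam F3. H2 over Pd/C saturates the disubstituted alkene to the lactam F4. IrCl(CO)(PPh3)2 with (Me2SiH)2O, then NaBH(OAc)3/AcOH, reduces the lactam carbonyl to CH2 without touching the lactones and gives the silyl ether F5. HF·pyridine in THF then returns to 31.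

Step 12. β-Elimination of the β-amido alkylzinc 18, or slow transmetalation at the hindered trisubstituted alkenyl iodide, may erode the coupling. The fallback is a cross-electrophile coupling that never forms an organozinc. It sets out from 7 and 17 with NiBr2(dme), 4,4'-di-tert-butyl-2,2'-bipyridine, Mn powder and NaI in DMA at rt, joining the alkyl radical from 7 to the alkenylnickel from 17. It comes back directly at 19 and makes no compound outside the list (F0).

Step 16. The zinc enolate may be protonated, or the carbamate nitrogen allylated in place of C7, and facial control of the 1,4-addition may be incomplete. The fallback separates the two events. It sets out from 24: the Cu(OTf)2-catalysed Et2Zn addition is run with TMSCl to give the trimethylsilyl enol ether F6. F6 is then allylated with allyl methyl carbonate and Pd2(dba)3/dppe in THF at 65 °C (Tsuji allylation of silyl enol ethers), which comes back to the route at 26.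

Further compounds
F1 | step 17 | 5-O-TBS cyclic imine (N1=C7a, C7 bearing prop-2-en-1-yl) | CC[C@H]1C(CC=C)C2=N[C@@H]([C@@H]3C[C@H](C)C(=O)O3)C[C@]24OC(=O)[C@H](C)[C@@H]4[C@@H]1O[Si](C)(C)C(C)(C)C
F2 | step 17 | N1-acryloyl enamide (C7a=C7, C7 bearing prop-2-en-1-yl, 5-O-TBS) | CC[C@H]1C(CC=C)=C2N(C(=O)C=C)[C@@H]([C@@H]3C[C@H](C)C(=O)O3)C[C@]24OC(=O)[C@H](C)[C@@H]4[C@@H]1O[Si](C)(C)C(C)(C)C
F3 | step 17 | Cα-oxo-Cβ,Cγ-didehydro lactam (5-O-TBS) | CC[C@H]1C2=C3N(C(=O)C=CC2)[C@@H]([C@@H]2C[C@H](C)C(=O)O2)C[C@]32OC(=O)[C@H](C)[C@@H]2[C@@H]1O[Si](C)(C)C(C)(C)C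
F4 | step 17 | Cα-oxo lactam (5-O-TBS) | CC[C@H]1C2=C3N(C(=O)CCC2)[C@@H]([C@@H]2C[C@H](C)C(=O)O2)C[C@]32OC(=O)[C@H](C)[C@@H]2[C@@H]1O[Si](C)(C)C(C)(C)C
F5 | step 17 | 5-O-TBS ether of 31 | CC[C@H]1C2=C3N(CCCC2)[C@@H]([C@@H]2C[C@H](C)C(=O)O2)C[C@]32OC(=O)[C@H](C)[C@@H]2[C@@H]1O[Si](C)(C)C(C)(C)C
F0 | step 12 | none | none
F6 | step 16 | trimethylsilyl enol ether of the 6β-ethyl ketone (C7=C7a–OSiMe3) | CC(C)(C)OC(=O)N[C@@H]([C@@H]1C[C@H](C)C(=O)O1)C[C@@]12OC(=O)[C@H](C)[C@@H]1[C@H](O[Si](C)(C)C(C)(C)C)[C@@H](CC)C=C2O[Si](C)(C)C
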